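The readings stem from a simulated flask for substances that don't exist.

Begin with the easy case. J and D are mirror images charged equally, so a catalyst without a hand would give L and Z alike, with an excess of zero. That is the zero of the scale, and the single-handed Q can lift the excess off it.

| flask | J | D | X | Q | remark | time |
|---|---|---|---|---|---|---|
| eta | 0.020 M | 0.020 M | 2.2 equiv | 0.5 mol% | run made earlier |  |
| delta | 0.020 M | 0.020 M | 2.2 equiv | 0.75 mol% | run made earlier |  |
| zeta | 0.030 M | 0.030 M | 2.2 equiv | 1 mol% | run made earlier |  |
| flask | 0.020 M | 0.020 M | 2.20 equiv | 1 mol% |  | 2.5 min |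

| run | time / s | L / % | Z / % |
|---|---|---|---|
| eta | 10.0 | 2.4 | 1.5 |
| eta | 15.0 | 2.3 | 2.3 |
| eta | 25.0 | 5.4 | 3.1 |
| eta | 50.0 | 9.1 | 5.7 |
| eta | 90.0 | 13.7 | 8.9 |
| delta | 20.0 | 6.3 | 4.4 |
| delta | 40.0 | 10.8 | 6.5 |
| delta | 50.0 | 13.0 | 8.2 |
| delta | 80.0 | 18.0 | 12.4 |
| delta | 90.0 | 19.3 | 12.6 |
| zeta | 10.0 | 9.2 | 6.3 |
| zeta | 25.0 | 17.8 | 11.8 |
| zeta | 40.0 | 22.8 | 15.8 |
| zeta | 60.0 | 27.5 | 18.9 |
| zeta | 90.0 | 32.2 | 23.6 |

(each reading ± 0.5 percentage points)

- Q is single-handed; J and D are mirror images of each other, charged as a racemate, each of them at the stated concentration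
- what was read earlier has a scatter of 0.5 percentage points, one standard deviation
- an excess is below zero if the other one leads

* L and Z together, in percent of the J and D charged together, at 2.5 min
* excess of L over Z in the product at 2.5 min
* whether the exchange between J and D keeps pace with the reaction: how far the product's excess at 2.5 min gets from its value without exchange to its value with instant exchange (above 80 % keeps pace, below 20 % hardly takes part, else lags behind)

Let a be the fraction of J's charge left and b the fraction of D's. L and Z are counted on J and D together, so without exchange a = 1 − 2L, and b follows from Z in the same way. If each substrate falls first order on one shared clock of Q and X, however these run down, ln a stays a fixed multiple of ln b. The last zeta reading, at 90.0 s, gives 1.62. This ratio of ln a to ln b is s, the selectivity factor. At 25.0 s the same run reads 1.63, while the plain ratio of L to Z is higher there than at 90.0 s, 1.51 against 1.36. So in zeta I read s as steady while the plain ratio falls, and I reckon on without exchange.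

Now draw the excess, (b − a)/(2 − a − b), against conversion, which is one minus the mean of a and b. It starts at (s − 1)/(s + 1) = 23.6 %. Instant exchange keeps a equal to b, so this start value is also the flat line to hold the curve against. Without exchange, set a = 0.5. Then b = 0.651, conversion is 42.4 % and the excess is 17.8 %. Next set b = 0.5. Then a = 0.326, conversion is 58.7 % and the excess is 14.8 %. Past that the curve sinks towards zero as a and b vanish.

The forecast gives 47 %, an excess of 18 %, and exchange that hardly takes part; in its words, “The excess therefore decays with conversion”. Its conversion lies between my landmarks, so my curve puts the excess between 17.8 % and 14.8 %, below the forecast's figure.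

The flask gives 49.0 %, an excess of 15.7 %, and exchange that hardly takes part, getting 6.7 % of the way.

    X + Q + J → Q + L (k = 1110 M⁻² s⁻¹)
    X + Q + D → Q + Z (k = 668 M⁻² s⁻¹)
    J ⇌ D (k = 7.41 × 10⁻⁴ s⁻¹)
    L ⇌ Z (k = 6.73 × 10⁻⁴ s⁻¹)
    2 Q ⇌ G (K = 1900 M⁻¹, k = 12.4 M⁻¹ s⁻¹)

Put the flask on the curve: D left at 59 % of its charge gives a = 0.421 and an excess of 16.6 %, against the 15.7 % found. Then raise Q to 1.7 mol%, with the other charges and the time held. That neighbouring flask reaches a yield of 59.8 % with 48 % of D left, so a = 0.308 and the curve gives 14.5 %. Its simulated excess is 13.7 %.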